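**Retrosynthetic overview**
1. Target ⇒ nonamethyl ether (nine O-demethylations) ⇒ pentacyclic bis-phenol. Both outer 3,5-dioxygenated rings are attached together in one double Ullmann O-arylation.
2. Pentacycle ⇒ open tri-aryl bis-ether with one Br on the central ring and one Br on the future furan ring. The dioxin C–O bond (Cu) and the furan C–C bond (Pd, C–H) are closed in one flask.
3. The dioxin partner ring enters as a C2v-symmetric 2-fluoroisophthalaldehyde. Its two CHO groups become two equivalent OH groups, so either one closes the same dioxin and the other remains for the outer aryl ether.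
4. All three CHO groups are masked phenols, unveiled in one triple Baeyer–Villiger oxidation. The two diaryl ethers come from two SNAr reactions on 2-bromo-6-methoxyhydroquinone, the Dakin product of 5-bromovanillin.
5. Ring order: all benzene rings are bought. The 1,4-dioxin and then the furan form in the same operation, and no ring is formed afterwards.

Assumption: the target has no stereocentre and no configurationally stable axis. It is therefore achiral, and no step has to set configuration.

Ring labels:
- A and E are the outer 3,5-dioxygenated phenyl rings.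
- B is the benzo ring of the dioxin that carries ring A.
- C is the central ring.
- D is the benzo ring of the furan that carries ring E.

**Step 1**
Reactants: 1 2-fluoro-4,6-dimethoxybenzaldehyde
Product: 2 3-bromo-2-fluoro-4,6-dimethoxybenzaldehyde
Conditions: NBS (1.05 equiv), MeCN, 0 °C → rt
Reagents that add atoms: N-bromosuccinimide, O=C1CCC(=O)N1Br
Why: Electrophilic aromatic bromination goes to C3, which is ortho to one OMe, para to the other and next to the small F, because the alternative site between the two OMe groups is more crowded.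

**Step 2**
Reactants: 1 2-fluoro-4,6-dimethoxybenzaldehyde
Product: 3 2-fluoro-4,6-dimethoxybenzene-1,3-dicarbaldehyde
Conditions: Cl2CHOMe (3 equiv), TiCl4 (4 equiv), CH2Cl2, 0 °C → rt; aq. HCl
Reagents that add atoms: dichloromethyl methyl ether, COC(Cl)Cl; water, O
Why: Rieche formylation attacks the same ortho/para-activated, F-flanked carbon as step 1, because the two OMe groups outweigh the deactivation by the first (Ti-bound) formyl group.

**Step 3**
Reactants: 4 5-bromovanillin (3-bromo-4-hydroxy-5-methoxybenzaldehyde)
Product: 6 2-bromo-6-methoxybenzene-1,4-diol, via aryl formate 5 (not isolated)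
Conditions: 30% H2O2, aq. NaOH, 0 °C → rt, N2; then HCl
Reagents that add atoms: hydrogen peroxide, OO
Why: In this Dakin oxidation the para-phenoxide drives aryl migration in the peroxide adduct, and the formate is hydrolysed in the alkaline medium.

**Step 4**
Reactants: 6 2-bromo-6-methoxybenzene-1,4-diol; 2 3-bromo-2-fluoro-4,6-dimethoxybenzaldehyde; 3 2-fluoro-4,6-dimethoxybenzene-1,3-dicarbaldehyde
Product: 8 2-[2-bromo-4-(2-bromo-6-formyl-3,5-dimethoxyphenoxy)-6-methoxyphenoxy]-4,6-dimethoxybenzene-1,3-dicarbaldehyde, via ring C–ring D monoether 7 (not isolated)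
Conditions: 6 + 2 (1.0 equiv), K2CO3 (4 equiv), degassed DMF, 80 °C; then 3 (1.1 equiv), 80 °C, same flask
Reagents that add atoms: none
Why: Two SNAr reactions are graded by steric demand, since only the open phenoxide (H on both sides) reaches the C–F of 2 (flanked by CHO and Br), while the remaining Br/OMe-flanked phenoxide needs the fluoride of 3, activated by two coplanar ortho-formyl groups, as in the preparation of tetra-ortho-substituted thyronine-type ethers from 2,6-disubstituted phenols.

**Step 5**
Reactants: 8 the trialdehyde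
Product: 10 2-[2-bromo-4-(2-bromo-6-hydroxy-3,5-dimethoxyphenoxy)-6-methoxyphenoxy]-4,6-dimethoxybenzene-1,3-diol, via tris-formate 9 (not isolated)
Conditions: mCPBA (4 equiv), CH2Cl2, 0 °C → rt; then MeOH, cat. HCl, rt, Ar
Reagents that add atoms: 3-chloroperoxybenzoic acid, OOC(=O)c1cccc(Cl)c1
Why: In this threefold Baeyer–Villiger (Dakin-type) oxidation every formyl group sits on a 2,4,6-trioxygenated ring, so aryl migration is fast and exclusive, and the phenols stay protected as formates until the peracid is gone.

**Step 6**
Reactants: 10 the dibromo triphenol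
Product: 12 1,3,6,10,12-pentamethoxy-[1]benzofuro[3,2-a]oxanthrene-4,9-diol, via dibenzodioxin bromide 11 (not isolated)
Conditions: CuI (20 mol %), N,N-dimethylglycine (40 mol %), Cs2CO3 (6 equiv), DMA (0.01 M), 100 °C, Ar; then Pd(OAc)2 (10 mol %), PCy3·HBF4 (20 mol %), PivOH (50 mol %), 130 °C, same flask
Reagents that add atoms: none
Why: Proposed new method: an orthogonal Cu/Pd relay in one flask, in which Cu(I) first couples the ring C bromide with one of the two equivalent flank phenoxides of the symmetric ring B (six-membered Ullmann closure; either OH gives the same dioxin and no ring is activated enough for a Smiles scramble), then Pd(0) inserts into the only C–Br left (ring D) and pivalate-assisted concerted metalation–deprotonation takes the ring C C–H lying between the tether oxygen and the tied-back dioxin oxygen rather than the one shielded by the in-plane OMe (closure there would also push two OMe groups together in the bay), and reductive elimination closes the furan; the closest known reaction types are the intramolecular Ullmann ether synthesis of dibenzo-p-dioxins from 2-(2-bromophenoxy)phenols and the Fagnou-type intramolecular direct arylation of 2-bromodiaryl ethers to dibenzofurans; no stereocentre is formed.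

**Step 7**
Reactants: 12 the pentacyclic bis-phenol; 13 1-iodo-3,5-dimethoxybenzene (3 equiv)
Product: 14 4,9-bis(3,5-dimethoxyphenoxy)-1,3,6,10,12-pentamethoxy-[1]benzofuro[3,2-a]oxanthrene
Conditions: CuI (20 mol %), picolinic acid (40 mol %), K3PO4, DMSO, 100 °C, Ar
Reagents that add atoms: none
Why: This is a ligand-accelerated Ullmann O-arylation in which the only two free OH groups are exactly the two that carry rings A and E, the aryl iodide is unhindered, and this catalyst system is the one used for 2,6-disubstituted phenols.

**Step 8**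
Reactants: 14 the nonamethyl ether
Product: 15 phlorofucofuroeckol A
Conditions: BBr3 (20 equiv), CH2Cl2, −78 °C → rt; ice-water; Sephadex LH-20
Reagents that add atoms: none
Why: In this Lewis-acid ether cleavage bromide attacks only the methyl carbons, so the diaryl ether, dioxin and furan C(sp2)–O bonds stay intact, and there is no stereocentre to scramble.

**Compound list**
1 | 2-fluoro-4,6-dimethoxybenzaldehyde | O=Cc1c(F)cc(OC)cc1OC | starting material
2 | 3-bromo-2-fluoro-4,6-dimethoxybenzaldehyde | O=Cc1c(F)c(Br)c(OC)cc1OC | intermediate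
3 | 2-fluoro-4,6-dimethoxybenzene-1,3-dicarbaldehyde | O=Cc1c(F)c(C=O)c(OC)cc1OC | intermediate
4 | 5-bromovanillin | O=Cc1cc(Br)c(O)c(OC)c1 | starting material
5 | 3-bromo-4-hydroxy-5-methoxyphenyl formate | O=COc1cc(Br)c(O)c(OC)c1 | intermediate
6 | 2-bromo-6-methoxybenzene-1,4-diol | Oc1cc(Br)c(O)c(OC)c1 | intermediate
7 | 3-bromo-2-(3-bromo-4-hydroxy-5-methoxyphenoxy)-4,6-dimethoxybenzaldehyde | O=Cc1c(Oc2cc(Br)c(O)c(OC)c2)c(Br)c(OC)cc1OC | intermediate
8 | 2-[2-bromo-4-(2-bromo-6-formyl-3,5-dimethoxyphenoxy)-6-methoxyphenoxy]-4,6-dimethoxybenzene-1,3-dicarbaldehyde | O=Cc1c(Oc2cc(Br)c(Oc3c(C=O)c(OC)cc(OC)c3C=O)c(OC)c2)c(Br)c(OC)cc1OC | intermediate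
9 | tris-formate of 10 (each CHO of 8 replaced by OCHO) | O=COc1c(Oc2cc(Br)c(Oc3c(OC=O)c(OC)cc(OC)c3OC=O)c(OC)c2)c(Br)c(OC)cc1OC | intermediate
10 | 2-[2-bromo-4-(2-bromo-6-hydroxy-3,5-dimethoxyphenoxy)-6-methoxyphenoxy]-4,6-dimethoxybenzene-1,3-diol | Oc1c(Oc2cc(Br)c(Oc3c(O)c(OC)cc(OC)c3O)c(OC)c2)c(Br)c(OC)cc1OC | intermediate
11 | 7-(2-bromo-6-hydroxy-3,5-dimethoxyphenoxy)-2,4,9-trimethoxydibenzo[b,e][1,4]dioxin-1-ol | Oc1c(Oc2cc3Oc4c(OC)cc(OC)c(O)c4Oc3c(OC)c2)c(Br)c(OC)cc1OC | intermediate
12 | 1,3,6,10,12-pentamethoxy-[1]benzofuro[3,2-a]oxanthrene-4,9-diol | Oc1c(OC)cc(OC)c2c1Oc1c(OC)cc3oc4c(O)c(OC)cc(OC)c4c3c1O2 | intermediate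
13 | 1-iodo-3,5-dimethoxybenzene | COc1cc(I)cc(OC)c1 | starting material
14 | 4,9-bis(3,5-dimethoxyphenoxy)-1,3,6,10,12-pentamethoxy-[1]benzofuro[3,2-a]oxanthrene | COc1cc(OC)cc(Oc2c(OC)cc(OC)c3c2Oc2c(OC)cc4oc5c(Oc6cc(OC)cc(OC)c6)c(OC)cc(OC)c5c4c2O3)c1 | intermediate
15 | phlorofucofuroeckol A (achiral) | Oc1cc(O)cc(Oc2c(O)cc(O)c3c2Oc2c(O)cc4oc5c(Oc6cc(O)cc(O)c6)c(O)cc(O)c5c4c2O3)c1 | target

**Total steps:** 8.
**Longest linear sequence:** 6. This is steps 3–8 from 4, or equally step 1 or 2 followed by steps 4–8 from 1.

**The three steps most likely to fail**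

**Step 6 (Cu/Pd relay).** The free phenoxides and the copper salts may slow the palladium stage on a very electron-rich, di-ortho-flanked bromide. The fallback sets out from 11, isolated after the copper stage, and comes back to the route at 14. Both free phenols are arylated first with 13 (CuI, picolinic acid, K3PO4, DMSO, 90 °C). The aryl iodide reacts far faster than the buried ring D bromide, and this gives the open penta-aryl bromide F1. With no phenoxide and no copper left, the furan is closed last on this fully etherified substrate (Pd(OAc)2, PCy3·HBF4, PivOH, K2CO3, DMA, 130 °C) to give 14. The step count is unchanged if the copper stage is counted as step 6.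

**Step 4 (second, tetra-ortho SNAr).** Under forcing conditions the phenoxide of 7 could decompose, or could attack the formyl-activated diaryl ether of another molecule, instead of adding to 3. The fallback sets out from 4 and 3 and comes back at 10. The crowded ether is made first from the two smallest partners. The phenoxide of 4 cannot be oxidised, has a single nucleophilic site and meets no activated diaryl ether. It is forced onto 3 (K2CO3, DMSO, 120 °C) to give the ring B–ring C trialdehyde F2. mCPBA converts this into the tris-formate F3, and acid methanolysis gives the triol F4. Only the ring C hydroxyl of that triol has two free ortho positions. SNAr with 2 (K2CO3, DMF, 80 °C) therefore puts ring D there and gives the monoaldehyde F5. An acid Dakin oxidation (H2O2, cat. H2SO4, MeOH), running through the aryl formate F6, then delivers 10. This costs two more steps.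

**Step 2 (second formylation of an already formylated ring).** The Ti-bound aldehyde may shut the ring down, or TiCl4 may cleave the OMe ortho to it. The fallback sets out from 2 and comes back at 3. It replaces the electrophilic substitution by a cross-coupling. Pd-catalysed reductive carbonylation of the C–Br bond (Pd(OAc)2, di(1-adamantyl)-n-butylphosphine, CO/H2 1:1, TMEDA, toluene, 100 °C) places the second formyl group on the carbon that step 1 has already marked. No new compound is made, and the longest linear sequence becomes 7.

**Further compounds**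
F1 | step 6 | 7-[2-bromo-6-(3,5-dimethoxyphenoxy)-3,5-dimethoxyphenoxy]-1-(3,5-dimethoxyphenoxy)-2,4,9-trimethoxydibenzo[b,e][1,4]dioxin | COc1cc(OC)cc(Oc2c(Oc3cc4Oc5c(OC)cc(OC)c(Oc6cc(OC)cc(OC)c6)c5Oc4c(OC)c3)c(Br)c(OC)cc2OC)c1
F2 | step 4 | 2-(2-bromo-4-formyl-6-methoxyphenoxy)-4,6-dimethoxybenzene-1,3-dicarbaldehyde | O=Cc1cc(Br)c(Oc2c(C=O)c(OC)cc(OC)c2C=O)c(OC)c1
F3 | step 4 | tris-formate of F4 (each CHO of F2 replaced by OCHO) | O=COc1cc(Br)c(Oc2c(OC=O)c(OC)cc(OC)c2OC=O)c(OC)c1
F4 | step 4 | 2-(2-bromo-4-hydroxy-6-methoxyphenoxy)-4,6-dimethoxybenzene-1,3-diol | Oc1cc(Br)c(Oc2c(O)c(OC)cc(OC)c2O)c(OC)c1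
F5 | step 4 | 3-bromo-2-[3-bromo-4-(2,6-dihydroxy-3,5-dimethoxyphenoxy)-5-methoxyphenoxy]-4,6-dimethoxybenzaldehyde | O=Cc1c(Oc2cc(Br)c(Oc3c(O)c(OC)cc(OC)c3O)c(OC)c2)c(Br)c(OC)cc1OC
F6 | step 4 | 3-bromo-2-[3-bromo-4-(2,6-dihydroxy-3,5-dimethoxyphenoxy)-5-methoxyphenoxy]-4,6-dimethoxyphenyl formate | O=COc1c(Oc2cc(Br)c(Oc3c(O)c(OC)cc(OC)c3O)c(OC)c2)c(Br)c(OC)cc1OC
F0 | step 2 | none | none
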